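**Retrosynthetic overview**
1. Theasinensin B ⇒ theasinensin A: one of the two homotopic gallates of the C2-symmetric dimer is removed last by enzymatic mono-deacylation.
2. Theasinensin A ⇒ dehydrotheasinensin A: reductive aromatisation opens the hemiketal ring and turns its sp3 centre into the biaryl axis.
3. Dehydrotheasinensin A ⇒ two molecules of EGCG o-quinone: quinone dimerisation forms the C2′–C2′ bond and closes the dihydrobenzofuran hemiketal ring, as in tea fermentation.
4. Ring order: rings A, B and C and the four sp3 stereocentres come intact from (−)-EGCG; the only ring made on the way is the transient hemiketal ring, formed in the coupling and opened in the reduction.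

Assumption: the SMILES does not encode the biaryl axis, so the natural (R)-axis atropisomer is taken as the goal; (−)-EGCG, the bulk catechin of green tea extract, counts as a cheap commercial starting material.

**Step 1**
Reactants: 1 (−)-epigallocatechin 3-O-gallate (EGCG), two molecules
Product: 4 theasinensin A, via EGCG o-quinone 2 (not isolated), via dehydrotheasinensin A 3 (not isolated)
Conditions: CuCl2·2H2O (2.2 equiv), H2O–MeOH 7:3, rt, 24 h; then L-ascorbic acid (5 equiv), 85 °C, 20 min; MCI gel CHP20P, then Sephadex LH-20
Reagents that add atoms: none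
Why: Oxidative quinone coupling as in tea fermentation: divalent copper oxidises ring B of 1 to the hydroxy-o-quinone 2, the enol carbon C2′ of one quinone adds 1,6 to C2′ of a second and the adduct is trapped as the cis-fused hemiketal hydrate 3 (its new sp3 centre set by the facial bias of the two 2R,3R flavan units), and ascorbic acid then reduces the ene-trione so that aromatisation transfers this central chirality to the (R) biaryl axis, which four ortho substituents lock; the acidic medium (pH about 2–3) spares the galloyl esters and suppresses C2 epimerisation, so the four flavan stereocentres are untouched.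

**Step 2**
Reactants: 4 theasinensin A
Product: 5 theasinensin B
Conditions: tannase (Aspergillus oryzae), NaOAc–AcOH buffer pH 5.5, 30 °C, N2, HPLC control, stopped at about 40% ester cleavage by acidifying to pH 3; Sephadex LH-20, then ODS
Reagents that add atoms: none
Why: Enzymatic ester hydrolysis (tannase, a serine hydrolase specific for galloyl esters, acyl–oxygen cleavage so the C3 oxygen and its configuration stay, the oxygen of water ending in gallic acid): because 4 is C2-symmetric its two gallates are homotopic and the first cleavage can give only one mono-ester, 5, while the second cleavage runs statistically at half the rate, so 5 builds up to roughly 40–50% with unreacted 4 recovered for another pass; no stereocentre is formed and the axis does not rotate at 30 °C.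

**Compound list**
1 | (−)-epigallocatechin 3-O-gallate (EGCG), 2R,3R | O=C(O[C@@H]1Cc2c(O)cc(O)cc2O[C@@H]1c1cc(O)c(O)c(O)c1)c1cc(O)c(O)c(O)c1 | starting material
2 | EGCG o-quinone: ring B of 1 oxidised to the 5′-hydroxy-3′,4′-quinone, flavan centres 2R,3R unchanged | O=C(O[C@@H]1Cc2c(O)cc(O)cc2O[C@@H]1C1=CC(=O)C(=O)C(O)=C1)c1cc(O)c(O)c(O)c1 | intermediate
3 | dehydrotheasinensin A, drawn as one hemiketal hydrate form: one EGCG unit keeps an aromatic ring B, the ring B of the other is a cyclohexenone with a gem-diol and a hemiketal carbon; the rings are joined C2′(sp2)–C2′(sp3 methine) and bridged by C3′–O–C(OH) into a cis-fused dihydrobenzofuran; both flavan units 2R,3R; the methine and hemiketal centres are single-configured but left unassigned in the SMILES | O=C(O[C@@H]1Cc2c(O)cc(O)cc2O[C@@H]1c1cc(O)c(O)c2OC3(O)C(c12)C([C@H]1Oc4cc(O)cc(O)c4C[C@H]1OC(=O)c1cc(O)c(O)c(O)c1)=CC(=O)C3(O)O)c1cc(O)c(O)c(O)c1 | intermediate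
4 | theasinensin A: C2-symmetric 2′,2′-linked dimer of EGCG, both units 2R,3R, (R) biaryl axis | O=C(O[C@@H]1Cc2c(O)cc(O)cc2O[C@@H]1c1cc(O)c(O)c(O)c1-c1c([C@H]2Oc3cc(O)cc(O)c3C[C@H]2OC(=O)c2cc(O)c(O)c(O)c2)cc(O)c(O)c1O)c1cc(O)c(O)c(O)c1 | intermediate
5 | theasinensin B: 2′,2′-linked EGCG–epigallocatechin dimer, both units 2R,3R, one 3-O-gallate, (R) biaryl axis | O=C(O[C@@H]1Cc2c(O)cc(O)cc2O[C@@H]1c1cc(O)c(O)c(O)c1-c1c([C@H]2Oc3cc(O)cc(O)c3C[C@H]2O)cc(O)c(O)c1O)c1cc(O)c(O)c(O)c1 | target

**Totals**
Total step count: 2. Longest linear sequence: 2 (1 → 4 → 5).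

**Steps most likely to fail** (the route has only two steps, so both are ranked, the riskier first)

Step 2. The risk is stopping at the mono-ester: the ceiling is statistical, both gallates may be lost, and 4, 5 and the bis-deacylated dimer must be separated. The fallback sets out from 1 and comes back to the route at 5, and moves the ester cleavage in front of the coupling. Part of 1 is hydrolysed to completion with tannase (pH 5.5, 30 °C) to give (−)-epigallocatechin F1. F1 (1 equiv) and 1 (3 equiv) are then co-oxidised with CuCl2 in aqueous MeOH as in step 1. EGC o-quinone F2 and the quinone 2 cross-couple to dehydrotheasinensin B F3 and to ring-swapped dehydrotheasinensin B F4, in which the other ring B carries the oxidised part. Ascorbic acid at 85 °C reduces both to 5. The EGCG homodimer 4 formed alongside is fed into step 2, and the small amount of theasinensin C F5 is removed on Sephadex LH-20.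

Step 1. The risks are over-oxidation of 3 to ring-contracted pigments and oligomers, tedious removal of copper, and loss of axis selectivity if the reduction is run at too high a pH. The fallback sets out from 1 and comes back to the route at 4. It replaces the one-pot copper sequence by a two-stage biocatalytic route with the ring-closed intermediate isolated. Compound 1 is oxidised under air with a polyphenol oxidase (mushroom tyrosinase or a fresh pear homogenate) at pH 5–6, which passes through 2 and lets 3 build up. The oxidation is stopped by acidifying to pH 2–3, and 3 is isolated on Sephadex LH-20 with acidic eluent. Pure 3 is then reduced in a separate flask with ascorbic acid at pH 3 to give 4. This fallback makes no compound outside the list (F0).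

**Further compounds**
F1 | step 2 | (−)-epigallocatechin (EGC), 2R,3R | O[C@@H]1Cc2c(O)cc(O)cc2O[C@@H]1c1cc(O)c(O)c(O)c1
F2 | step 2 | EGC o-quinone: ring B of F1 as the 5′-hydroxy-3′,4′-quinone | O[C@@H]1Cc2c(O)cc(O)cc2O[C@@H]1C1=CC(=O)C(=O)C(O)=C1
F3 | step 2 | dehydrotheasinensin B, hemiketal hydrate with the EGCG ring B aromatic and the EGC ring B as the hydrated cyclohexenetrione; methine and hemiketal centres unassigned | O=C(O[C@@H]1Cc2c(O)cc(O)cc2O[C@@H]1c1cc(O)c(O)c2OC3(O)C(c12)C([C@H]1Oc4cc(O)cc(O)c4C[C@H]1O)=CC(=O)C3(O)O)c1cc(O)c(O)c(O)c1
F4 | step 2 | ring-swapped dehydrotheasinensin B, hemiketal hydrate with the EGC ring B aromatic and the EGCG ring B as the hydrated cyclohexenetrione; methine and hemiketal centres unassigned | O[C@@H]1Cc2c(O)cc(O)cc2O[C@@H]1c1cc(O)c(O)c2OC3(O)C(c12)C([C@H]1Oc4cc(O)cc(O)c4C[C@H]1OC(=O)c1cc(O)c(O)c(O)c1)=CC(=O)C3(O)O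
F5 | step 2 | theasinensin C: 2′,2′-linked dimer of EGC, both units 2R,3R, (R) biaryl axis | O[C@@H]1Cc2c(O)cc(O)cc2O[C@@H]1c1cc(O)c(O)c(O)c1-c1c([C@H]2Oc3cc(O)cc(O)c3C[C@H]2O)cc(O)c(O)c1O
F0 | step 1 | none | none
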